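**Retrosynthetic overview**
- Target ⇒ Claisen–Schmidt disconnection of the enone C=C (made last): the (R)-7-acetyl-dihydrobenzofuran plus 4-hydroxybenzaldehyde.
- (R)-7-acetyl-2-(2-hydroxypropan-2-yl)-4-methoxy-2,3-dihydrobenzofuran ⇒ C2–O1 ring bond: catalytic asymmetric epoxidation and 5-exo phenoxide closure of 2-hydroxy-4-methoxy-3-prenylacetophenone. This one operation closes the ring and sets the only stereocentre.
- 3-Prenylphenol ⇒ O→C [1,3] prenyl shift of the 2-O-prenyl ether ⇒ paeonol plus prenyl bromide.
- Ring order: both benzene rings are bought; the dihydrofuran ring is the only ring formed (third step).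

Assumption: the enantiomer of the bis-hydroxamic acid ligand in step 3 is chosen for oxygen delivery to the Si face of the prenyl CH= carbon. The sense of induction is not established for phenols; the first run (cyclised ketone checked against the fallback sample) settles the choice between the two equally available enantiomers.

**Step 1**
Reactants: 1 paeonol (1-(2-hydroxy-4-methoxyphenyl)ethan-1-one); 2 prenyl bromide (1-bromo-3-methylbut-2-ene)
Product: 3 1-[4-methoxy-2-(3-methylbut-2-en-1-yloxy)phenyl]ethan-1-one
Conditions: 2 (1.3 equiv), K2CO3 (2 equiv), acetone, reflux, 12 h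
Reagents that add atoms: none
Why: Williamson ether synthesis, in which the phenoxide of 1 (the only acidic OH) displaces bromide from the primary allylic carbon to give the unrearranged prenyl ether.

**Step 2**
Reactants: 3 1-[4-methoxy-2-(3-methylbut-2-en-1-yloxy)phenyl]ethan-1-one
Product: 4 1-[2-hydroxy-4-methoxy-3-(3-methylbut-2-en-1-yl)phenyl]ethan-1-one
Conditions: montmorillonite K10 clay (acid-treated aluminosilicate, idealised Al2Si4O10(OH)2·nH2O; 1 g per g of 3), CH2Cl2, 0 °C → rt, 1–3 h; filter; chromatography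
Reagents that add atoms: none
Why: Acid-clay-catalysed formal [1,3]-sigmatropic O→C prenyl shift, known for 2-prenyloxyacetophenones: ionisation on the clay gives a tight phenol/prenyl-cation pair that recombines through its primary terminus at the adjacent C3, which is activated by both oxygens, with the 5-prenyl isomer as a separable minor product.

**Step 3**
Reactants: 4 1-[2-hydroxy-4-methoxy-3-(3-methylbut-2-en-1-yl)phenyl]ethan-1-one
Product: 6 1-[(2R)-2-(2-hydroxypropan-2-yl)-4-methoxy-2,3-dihydro-1-benzofuran-7-yl]ethan-1-one, via epoxide 5 (not isolated)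
Conditions: Hf(OtBu)4 (10 mol%), BHA ligand N,N′-(trans-cyclohexane-1,2-diyl)bis(N-hydroxy-2,2-diphenylacetamide) (12 mol%, whichever enantiomer leads to (S)-5), DMPU (0.2 equiv), cumene hydroperoxide (1.2 equiv), 4 Å MS, toluene, 0 °C → rt, 24 h; then K2CO3 (0.5 equiv), MeOH, rt, 2 h, one pot
Reagents that add atoms: cumene hydroperoxide, CC(C)(OO)c1ccccc1
Why: Proposed new method: a phenol-directed asymmetric epoxidation–cycloetherification in which the tetravalent hafnium bis-hydroxamate binds 4 as a κ2-O,O acylphenoxide chelate beside an η2-cumylperoxide (eight-coordinate Hf), so that oxygen is passed intramolecularly to the Si face of the neighbouring prenyl CH= carbon inside the C2-symmetric ligand pocket to give (S)-epoxide 5, and K2CO3/MeOH then drives 5-exo-tet phenoxide opening at that carbon with clean inversion to the (R)-dihydrobenzofuran, the epoxide oxygen ending as the tertiary OH; the closest known reaction types are the hydroxyl-directed Zr/Hf bis-hydroxamate epoxidation of aliphatic homoallylic and bishomoallylic alcohols and the racemic VO(acac)2/t-BuOOH epoxidation–cyclisation of ortho-prenylphenols, while a phenol or chelating acylphenoxide as the directing group in the asymmetric version has not been shown.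

**Step 4**
Reactants: 6 1-[(2R)-2-(2-hydroxypropan-2-yl)-4-methoxy-2,3-dihydro-1-benzofuran-7-yl]ethan-1-one; 7 4-hydroxybenzaldehyde
Product: 9 (2E)-3-(4-hydroxyphenyl)-1-[(2R)-2-(2-hydroxypropan-2-yl)-4-methoxy-2,3-dihydro-1-benzofuran-7-yl]prop-2-en-1-one, via aldol adduct 8 (not isolated)
Conditions: 7 (1.2 equiv), KOH (50% aq., 10 equiv), EtOH, rt, 36 h, N2; then 1 M HCl to pH 5 at 0 °C
Reagents that add atoms: none
Why: Claisen–Schmidt condensation, in which the methyl-ketone enolate of 6 adds to 7 and aldol adduct 8 loses water by E1cB to the thermodynamically favoured (E)-enone; 6 has no free ortho-OH (no flavanone formation) and its C2 stereocentre bears no acidic hydrogen, so it is untouched.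

**Compound list**
1 | paeonol, 1-(2-hydroxy-4-methoxyphenyl)ethan-1-one | CC(=O)c1ccc(OC)cc1O | starting material
2 | prenyl bromide, 1-bromo-3-methylbut-2-ene | CC(C)=CCBr | starting material
3 | 1-[4-methoxy-2-(3-methylbut-2-en-1-yloxy)phenyl]ethan-1-one | CC(=O)c1ccc(OC)cc1OCC=C(C)C | intermediate
4 | 1-[2-hydroxy-4-methoxy-3-(3-methylbut-2-en-1-yl)phenyl]ethan-1-one | CC(=O)c1ccc(OC)c(CC=C(C)C)c1O | intermediate
5 | 1-(3-{[(2S)-3,3-dimethyloxiran-2-yl]methyl}-2-hydroxy-4-methoxyphenyl)ethan-1-one | CC(=O)c1ccc(OC)c(C[C@@H]2OC2(C)C)c1O | intermediate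
6 | 1-[(2R)-2-(2-hydroxypropan-2-yl)-4-methoxy-2,3-dihydro-1-benzofuran-7-yl]ethan-1-one | COc1ccc(C(C)=O)c2c1C[C@H](C(C)(C)O)O2 | intermediate
7 | 4-hydroxybenzaldehyde | O=Cc1ccc(O)cc1 | starting material
8 | 3-hydroxy-3-(4-hydroxyphenyl)-1-[(2R)-2-(2-hydroxypropan-2-yl)-4-methoxy-2,3-dihydro-1-benzofuran-7-yl]propan-1-one (both carbinol epimers) | COc1ccc(C(=O)CC(O)c2ccc(O)cc2)c2c1C[C@H](C(C)(C)O)O2 | intermediate
9 | (2E)-3-(4-hydroxyphenyl)-1-[(2R)-2-(2-hydroxypropan-2-yl)-4-methoxy-2,3-dihydro-1-benzofuran-7-yl]prop-2-en-1-one | COc1ccc(C(=O)/C=C/c2ccc(O)cc2)c2c1C[C@H](C(C)(C)O)O2 | target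

**Totals and risks**
Total step count: 4. Longest linear sequence: 4 (from 1).

Most likely to fail, first: step 3, the new step. The hydrogen-bonded acylphenol may direct poorly, giving low conversion or low ee. The Lewis-acidic hafnium may open epoxide 5 in the 6-endo sense to the 3-hydroxy-2,2-dimethylchroman before the basic finish. The facial sense is not established (see the assumption). The ee of 6 is to be measured by chiral HPLC and raised by recrystallisation if needed. The fallback uses known chemistry, sets out from 4 and comes back at 6. Acetylation (Ac2O, pyridine, DMAP, CH2Cl2) gives 6-acetyl-3-methoxy-2-(3-methylbut-2-en-1-yl)phenyl acetate F3. Shi epoxidation with the L-fructose-derived ketone 1,2:4,5-di-O-isopropylidene-β-L-erythro-2,3-hexodiulo-2,6-pyranose (30 mol%), Oxone (2KHSO5·KHSO4·K2SO4), K2CO3 and Bu4NHSO4 in MeCN/dimethoxymethane/aqueous Na2B4O7 buffer at 0 °C gives 6-acetyl-2-{[(2S)-3,3-dimethyloxiran-2-yl]methyl}-3-methoxyphenyl acetate F4. The D-fructose ketone gives the (R)-epoxide from R–CH=CMe2 alkenes, so its antipode gives (S). K2CO3 in MeOH at rt then removes the acetate, and the freed phenoxide closes 5-exo with inversion to 6.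

Second: step 2. The clay can give the 5-prenyl isomer, loss of the prenyl group back to 1, or acid cyclisation of 4 to a 2,2-dimethylchroman. The fallback sets out from 2 and comes back at 4, with commercial 2,4-dihydroxyacetophenone F1 taking the place of 1. Direct C-prenylation of its dianion with 2 in 10% aqueous KOH at rt goes at C3, between the two oxygens, to give 1-[2,4-dihydroxy-3-(3-methylbut-2-en-1-yl)phenyl]ethan-1-one F2 (known, modest yield, separable from the 5-isomer). MeI, K2CO3 and acetone then methylate only the non-chelated 4-OH to give 4.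

Third: step 4. The phenoxide form of 7 is a poor electrophile, so the condensation may stall. The fallback sets out from 6 and comes back at 9. Condensation of 6 with commercial 4-(oxan-2-yloxy)benzaldehyde F5 (KOH, EtOH, rt), a neutral and more electrophilic aldehyde, gives (2E)-1-[(2R)-2-(2-hydroxypropan-2-yl)-4-methoxy-2,3-dihydro-1-benzofuran-7-yl]-3-[4-(oxan-2-yloxy)phenyl]prop-2-en-1-one F6. p-TsOH·H2O (cat.) in MeOH at rt then removes the acetal without touching the tertiary alcohol and gives 9.

**Further compounds**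
F1 | step 2 | 2,4-dihydroxyacetophenone, 1-(2,4-dihydroxyphenyl)ethan-1-one (commercial) | CC(=O)c1ccc(O)cc1O
F2 | step 2 | 1-[2,4-dihydroxy-3-(3-methylbut-2-en-1-yl)phenyl]ethan-1-one | CC(=O)c1ccc(O)c(CC=C(C)C)c1O
F3 | step 3 | 6-acetyl-3-methoxy-2-(3-methylbut-2-en-1-yl)phenyl acetate | CC(=O)Oc1c(C(C)=O)ccc(OC)c1CC=C(C)C
F4 | step 3 | 6-acetyl-2-{[(2S)-3,3-dimethyloxiran-2-yl]methyl}-3-methoxyphenyl acetate | CC(=O)Oc1c(C(C)=O)ccc(OC)c1C[C@@H]2OC2(C)C
F5 | step 4 | 4-(oxan-2-yloxy)benzaldehyde (commercial) | O=Cc1ccc(OC2CCCCO2)cc1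
F6 | step 4 | (2E)-1-[(2R)-2-(2-hydroxypropan-2-yl)-4-methoxy-2,3-dihydro-1-benzofuran-7-yl]-3-[4-(oxan-2-yloxy)phenyl]prop-2-en-1-one (both acetal epimers) | COc1ccc(C(=O)/C=C/c2ccc(OC3CCCCO3)cc2)c2c1C[C@H](C(C)(C)O)O2
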